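The readings were generated by integration for an exercise, and the scatter is random.

**The vessel.** A closed, stirred vessel held D, J and catalyst X, with half the X of the eta run, and I wanted the ratio of G to Z at three times.

| setting | eta | flask |
|---|---|---|
| D | 27 mM | 27 mM |
| J | 6.75 mM | 6.75 mM |
| X | 5.4 mM | 2.7 mM |
| remark | run made earlier |  |
| time |  | 50 h |

eta run (percent of the D and J together charged)

| time / h | G / % | Z / % |
|---|---|---|
| 1.33 | 9.8 | 10.6 |
| 4.00 | 14.9 | 18.5 |
| 6.00 | 16.7 | 19.7 |
| 10.0 | 19.3 | 21.7 |

(readings scatter by 0.5 percentage points)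

- ratio of G to Z at 4.0 min
- ratio of G to Z at 2.0 h
- ratio of G to Z at 50 h

**Charge ratio.** I folded the charges into one number, the charge ratio 0.250, which is J over D as they went in. At 4.0 min, far earlier than the first eta reading, I took D and J to stand nearly as charged. I supposed that both products arise on X, so I set G per Z equal to a selectivity factor times this ratio, with X cancelling.

**Both ends.** In the eta run, between 1.33 h and 4.00 h, G grew by 0.646 per unit of Z. The first reading stood higher, at 0.925, so I took the eta ratio to have begun higher still, as far as readings with this scatter can tell. If it fell in a straight line to that slope by the first reading, it began at 1.20, which makes the selectivity factor 4.81.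

**One number?** It was not enough. The charge ratio serves the start, but the later eta ratios ran from 0.805 to 0.889. For 2.0 h and 50 h I therefore committed to the midpoint of these two, 0.847, and the effect of less X remained a guess.

**The result.** The forecast gave 1, 0.92 and 0.95, saying of the first, "I guess about 1.0, with wide limits". The flask gave 1.94, 0.875 and 0.883, so its ratio at 4.0 min stood above my 1.20. In this flask G and Z stood level at 1.18 h, at 4.95% each. Divided by the charge ratio, the flask's early value gives 7.77.

    D ⇌ J (K = 0.0710, k = 5.19 × 10⁻⁵ s⁻¹)
    D + X → X + Z (k = 0.00612 M⁻¹ s⁻¹)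
    X + J → X + G (k = 0.0516 M⁻¹ s⁻¹)
    2 D → E (k = 9.56 × 10⁻⁴ M⁻¹ s⁻¹)
    Z + X ⇌ L + X, rate k5*[X]*[Z] forward; the back reaction follows from the equilibrium constant (K = 1.40, k = 0.00520 M⁻¹ s⁻¹)
    X → Q (k = 2.86 × 10⁻⁵ s⁻¹)

**Second flask.** With 46 mM of D, the charge ratio is 0.147, and this gives 1.14 at 4.0 min. The computed ratio in that flask is 1.17.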